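**Retrosyn­thetic overview**
1. Building blocks: tetradecan-2-one 1 (the chain plus the future acetyl group) and 2-(hydroxymethyl)-6-methoxyphenol 2 (the arene, bought intact; no ring is formed in the route).
2. ArCH2–C(α) disconnection: 1 plus o-quinone methide 3 (from 2) gives the (R)-α-benzylated ketone 4 by amine-catalysed asymmetric alkylation; this sets the only stereocenter.
3. Arene para C–H to C=O: phenol 4 to p-quinone 5.
4. C–OAc from C–C(O)CH3 at the stereocenter: Baeyer–Villiger oxidation of 5 to 6 with retention; the acetyl of 1 becomes the acetate.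
5. Hydroquinone 7 from quinone 6 by two-electron reduction in the last step.

Assumption: hydroxy ketone and cyclic hemiketal (chroman-2-ol) ring–chain tautomers are counted as one compound and drawn open-chain, and the pseudoenantiomer of the amine catalyst that gives the R product in step 1 is chosen by trial.

**Route**

Step 1
Reactants: 1 tetradecan-2-one; 2 2-(hydroxymethyl)-6-methoxyphenol
Product: 4 (3R)-3-[(2-hydroxy-3-methoxyphenyl)methyl]tetradecan-2-one, via o-quinone methide 3 (not isolated)
Conditions: 9-amino-9-deoxy-epi-quinidine or 9-amino-9-deoxy-epi-quinine (20 mol%, the one that delivers the R ketone), (PhO)2P(O)OH (50 mol%), 1 (3 equiv), toluene, 40 °C; 2 added over 12 h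
Reagents that add atoms: none
Why: Proposed new method: the phosphoric acid dehydrates 2 to the o-quinone methide 3 at low steady-state concentration while the primary amine condenses with 1 to the more substituted (Z)-enamine (C2=C3, favoured with primary amines because the N–H avoids allylic strain), and the catalyst ammonium N–H hydrogen-bonds the carbonyl oxygen of 3 so that its CH2 terminus is delivered to one enamine face, setting C3 as R; closure of the adduct to the chromanol hemiketal takes the product out of the enamine cycle, which protects the new α-stereocenter and stops a second alkylation; the closest known reaction type is the enamine-catalysed asymmetric Michael-type α-alkylation of aldehydes by in situ generated o-quinone methides (together with branched-selective primary-amine-catalysed conjugate additions of alkyl methyl ketones), not yet shown for an acyclic methyl ketone at its methylene carbon with an unsubstituted o-quinone methide released by acid from a salicyl alcohol.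

Step 2
Reactants: 4 (3R)-3-[(2-hydroxy-3-methoxyphenyl)methyl]tetradecan-2-one
Product: 5 (3R)-3-[(5-methoxy-3,6-dioxocyclohexa-1,4-dien-1-yl)methyl]tetradecan-2-one
Conditions: (KSO3)2NO (2.5 equiv), KH2PO4 (aq., pH 6), acetone/H2O, 0 °C to rt
Reagents that add atoms: potassium nitrosodisulfonate (Fremy's salt), [K+].[K+].[O]N(S(=O)(=O)[O-])S(=O)(=O)[O-]
Why: Teuber oxidation, in which the nitroxyl radical abstracts the phenolic hydrogen and a second equivalent oxygenates the free para position to give the p-quinone, the open-chain phenol being drained from the hemiketal equilibrium and the α-stereocenter left untouched at pH 6.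

Step 3
Reactants: 5 (3R)-3-[(5-methoxy-3,6-dioxocyclohexa-1,4-dien-1-yl)methyl]tetradecan-2-one
Product: 6 (2R)-1-(5-methoxy-3,6-dioxocyclohexa-1,4-dien-1-yl)tridecan-2-yl acetate
Conditions: mCPBA (2.5 equiv), CF3CO2H (1 equiv), CH2Cl2, 0 °C to rt, dark
Reagents that add atoms: mCPBA (3-chloroperoxybenzoic acid), OOC(=O)c1cccc(Cl)c1
Why: Baeyer–Villiger oxidation, in which the secondary alkyl group of the Criegee adduct migrates in preference to methyl and with retention of configuration, so the R ketone gives the R acetate while the electron-poor quinone resists the electrophilic peracid.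

Step 4
Reactants: 6 (2R)-1-(5-methoxy-3,6-dioxocyclohexa-1,4-dien-1-yl)tridecan-2-yl acetate
Product: 7 (2R)-1-(2,5-dihydroxy-3-methoxyphenyl)tridecan-2-yl acetate
Conditions: Na2S2O4 (3 equiv), EtOAc/H2O, rt, argon
Reagents that add atoms: none
Why: Dithionite reduction of the p-quinone to the hydroquinone by electron transfer in a neutral two-phase system, which leaves the secondary acetate and the stereocenter untouched.

**Compound list**
1 | tetradecan-2-one | CCCCCCCCCCCCC(C)=O | starting material
2 | 2-(hydroxymethyl)-6-methoxyphenol (o-vanillyl alcohol) | COc1cccc(CO)c1O | starting material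
3 | 2-methoxy-6-methylidenecyclohexa-2,4-dien-1-one (o-quinone methide) | C=C1C=CC=C(OC)C1=O | intermediate
4 | (3R)-3-[(2-hydroxy-3-methoxyphenyl)methyl]tetradecan-2-one | CCCCCCCCCCC[C@H](Cc1cccc(OC)c1O)C(C)=O | intermediate
5 | (3R)-3-[(5-methoxy-3,6-dioxocyclohexa-1,4-dien-1-yl)methyl]tetradecan-2-one | CCCCCCCCCCC[C@H](CC1=CC(=O)C=C(OC)C1=O)C(C)=O | intermediate
6 | (2R)-1-(5-methoxy-3,6-dioxocyclohexa-1,4-dien-1-yl)tridecan-2-yl acetate | CCCCCCCCCCC[C@H](CC1=CC(=O)C=C(OC)C1=O)OC(C)=O | intermediate
7 | (2R)-1-(2,5-dihydroxy-3-methoxyphenyl)tridecan-2-yl acetate | CCCCCCCCCCC[C@H](Cc1cc(O)cc(OC)c1O)OC(C)=O | target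

**Totals**
Total step count: 4. Longest linear sequence: 4.

**Steps most likely to fail**

Step 1 (the new alkylation) is the largest risk. Four things can go wrong:
- the acid may release 3 from a primary salicyl alcohol too slowly at 40 °C;
- 3 may N-benzylate the amine catalyst or condense with electron-rich arenes;
- some alkylation may occur at the methyl carbon of 1, giving the achiral linear isomer;
- the enantiomeric excess is unproven and is to be measured on 4 by chiral HPLC.

Fallback, known chemistry, setting out from 2 and coming back at 4: 2 is condensed with 4-CH3C6H4SO2Na in aqueous HCO2H to the sulfone 2-methoxy-6-{[(4-methylphenyl)sulfonyl]methyl}phenol F1. With NaHCO3, F1 releases 3 under mild base in the presence of purchased tridecanal and (S)-α,α-diphenylprolinol trimethylsilyl ether (20 mol%). The aldehyde has a single α-site and this enamine alkylation of aldehydes by o-quinone methides is established; it gives (2R)-2-[(2-hydroxy-3-methoxyphenyl)methyl]tridecanal F2, held as its lactol. CH3MgBr (3 equiv, THF, −78 to 0 °C) converts F2 into the carbinol epimers (3R)-3-[(2-hydroxy-3-methoxyphenyl)methyl]tetradecan-2-ol F3. SO3·pyridine/DMSO/i-Pr2NEt then oxidises F3 to 4. This costs three extra steps.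

Step 3 (Baeyer–Villiger on the quinone) is the second risk. The oxidation of an acyclic methyl ketone is slow, and on long exposure the peracid may attack the methoxy-substituted C=C or a quinone carbonyl.

Fallback, setting out from 4 and coming back at 6: the phenol is masked with Ac2O/pyridine as 2-methoxy-6-[(2R)-2-acetyltridecyl]phenyl acetate F6. Baeyer–Villiger oxidation with mCPBA/CF3CO2H on this deactivated arene gives (2R)-1-[2-(acetyloxy)-3-methoxyphenyl]tridecan-2-yl acetate F7. Pyrrolidine (1.1 equiv, CH2Cl2, 0 °C) cleaves only the aryl acetate to (2R)-1-(2-hydroxy-3-methoxyphenyl)tridecan-2-yl acetate F8. Oxidation of F8 with (KSO3)2NO then gives 6. The peracid never meets a quinone, at the cost of two extra steps.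

Step 2 (Fremy oxidation) is the third risk. Attack at the methoxy-bearing ortho carbon would give an o-quinone, and the hemiketal may open slowly.

Fallback, setting out from 4 and coming back at 5: 4 is coupled at 0 °C and pH 9 (NaHCO3/Na2CO3) with 4-diazoniobenzenesulfonate, made from sulfanilic acid, NaNO2 and HCl. This gives the para-azo phenol 4-[(E)-{4-hydroxy-3-methoxy-5-[(2R)-2-acetyltridecyl]phenyl}diazenyl]benzenesulfonic acid F4. Na2S2O4 in aqueous ethanol cleaves the N=N bond to (3R)-3-[(5-amino-2-hydroxy-3-methoxyphenyl)methyl]tetradecan-2-one F5. FeCl3 in dilute HCl oxidises the p-aminophenol F5 to 5. The para oxygen is thus introduced through a C–N bond instead of by radical oxygenation. The base exposure must be kept short and cold to protect the α-stereocenter.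

**Further compounds**
F1 | step 1 | 2-methoxy-6-{[(4-methylphenyl)sulfonyl]methyl}phenol | COc1cccc(CS(=O)(=O)c2ccc(C)cc2)c1O
F2 | step 1 | (2R)-2-[(2-hydroxy-3-methoxyphenyl)methyl]tridecanal | CCCCCCCCCCC[C@H](Cc1cccc(OC)c1O)C=O
F3 | step 1 | (3R)-3-[(2-hydroxy-3-methoxyphenyl)methyl]tetradecan-2-ol (both C2 epimers) | CCCCCCCCCCC[C@H](Cc1cccc(OC)c1O)C(C)O
F4 | step 2 | 4-[(E)-{4-hydroxy-3-methoxy-5-[(2R)-2-acetyltridecyl]phenyl}diazenyl]benzenesulfonic acid | CCCCCCCCCCC[C@H](Cc1cc(/N=N/c2ccc(cc2)S(=O)(=O)O)cc(OC)c1O)C(C)=O
F5 | step 2 | (3R)-3-[(5-amino-2-hydroxy-3-methoxyphenyl)methyl]tetradecan-2-one | CCCCCCCCCCC[C@H](Cc1cc(N)cc(OC)c1O)C(C)=O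
F6 | step 3 | 2-methoxy-6-[(2R)-2-acetyltridecyl]phenyl acetate | CCCCCCCCCCC[C@H](Cc1cccc(OC)c1OC(C)=O)C(C)=O
F7 | step 3 | (2R)-1-[2-(acetyloxy)-3-methoxyphenyl]tridecan-2-yl acetate | CCCCCCCCCCC[C@H](Cc1cccc(OC)c1OC(C)=O)OC(C)=O
F8 | step 3 | (2R)-1-(2-hydroxy-3-methoxyphenyl)tridecan-2-yl acetate | CCCCCCCCCCC[C@H](Cc1cccc(OC)c1O)OC(C)=O
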